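**Plan**
1. Ring locants used for the target: O1, C2 (ring CH2), C3 (aroyl), C4 (CH2OH), C5 (aryl). Retrosynthetic cuts, in order: the three O–Si bonds; O1–C2 together with the syringyl C(aryl)–C(=O) bond; C2–C3 (C2 as a one-carbon Mannich unit); C4–C5 (aldol).
2. Enabling feature: O1 is β to the C3 ketone through C2, so O1–C2 is an oxa-Michael bond. The chain O1–C5–C4–C3–C(=O) is also a latent γ-butyrolactone, so the ether oxygen can begin as the alkyl oxygen of an α-methylene lactone whose carbonyl carbon becomes the aryl ketone.
3. Forward: an auxiliary-controlled aldol of a succinate imide with O-silyl vanillin closes a temporary lactone ring that is not in the target. The carboxyl is reduced to the C4 CH2O arm and the lactone is α-methylenated. An aryllithium then opens the lactone and the freed benzylic alkoxide closes the tetrahydrofuran, the only ring made (both arenes are bought). Desilylation ends the route.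
4. Stereochemistry: C5 and C4 come from the (S)-4-benzyloxazolidinone-directed boron syn aldol (trans lactone). C3 is set by thermodynamic equilibration α to the ketone, giving the all-trans ring.

Key step: step 9

Remark on the chemistry: the target SMILES corresponds to the (3S,4R,5S) all-trans tetrahydrofuran. (S)-4-Benzyloxazolidin-2-one, methyl 4-chloro-4-oxobutanoate and 4-bromo-2,6-dimethoxyphenol are assumed to be purchasable.

**Step 1**
Reactants: 1 vanillin
Product: 2 3-methoxy-4-(triisopropylsilyloxy)benzaldehyde
Conditions: TIPSCl, imidazole, DMF, rt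
Reagents that add atoms: triisopropylsilyl chloride, CC(C)[Si](Cl)(C(C)C)C(C)C
Why: Routine phenol silylation; the bulky triisopropylsilyl ether is chosen to survive the later basic peroxide, borane and organolithium steps.

**Step 2**
Reactants: 3 (S)-4-benzyloxazolidin-2-one; 4 methyl 4-chloro-4-oxobutanoate
Product: 5 methyl 4-[(S)-4-benzyl-2-oxooxazolidin-3-yl]-4-oxobutanoate
Conditions: Et3N, DMAP (cat.), CH2Cl2, 0 °C to rt
Reagents that add atoms: none
Why: DMAP-catalysed N-acylation of the oxazolidinone by the acid chloride gives the succinate imide needed for auxiliary-controlled enolization.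

**Step 3**
Reactants: 5 succinate imide; 2 O-silyl vanillin
Product: 7 (S)-4-benzyl-3-{(2S,3S)-2-[3-methoxy-4-(triisopropylsilyloxy)phenyl]-5-oxotetrahydrofuran-3-carbonyl}oxazolidin-2-one, via syn-aldol hydroxy ester 6 (not isolated)
Conditions: Bu2BOTf, iPr2NEt, CH2Cl2, 0 °C; 2, −78 to 0 °C; pH 7 buffer, MeOH, H2O2; then PPTS (cat.), CH2Cl2, rt
Reagents that add atoms: none
Why: Evans syn aldol, in which Bu2BOTf/iPr2NEt enolizes the imide (not the ester) to the Z boron enolate, which adds through a Zimmerman–Traxler chair on the face opposite the benzyl group to set the carbinol and α-carbon centers (S,S), after which the γ-hydroxy ester lactonizes to the trans-4,5-disubstituted lactone, which also blocks retro-aldol.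

**Step 4**
Reactants: 7 lactone imide
Product: 8 (2S,3S)-2-[3-methoxy-4-(triisopropylsilyloxy)phenyl]-5-oxotetrahydrofuran-3-carboxylic acid
Conditions: LiOH, H2O2, THF/H2O, 0 °C; Na2SO3; HCl to pH 2
Reagents that add atoms: hydrogen peroxide (acting as LiOOH), OO
Why: Lithium hydroperoxide cleaves the exocyclic imide carbonyl selectively (standard oxazolidinone auxiliary hydrolysis), and any lactone opened by hydroxide recloses on acidification.

**Step 5**
Reactants: 8 lactone acid
Product: 9 (4R,5S)-4-(hydroxymethyl)-5-[3-methoxy-4-(triisopropylsilyloxy)phenyl]dihydrofuran-2(3H)-one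
Conditions: BH3·SMe2, THF, 0 °C to rt; MeOH quench
Reagents that add atoms: none
Why: Borane reduces a carboxylic acid through its acyloxyborane much faster than a γ-lactone, so the primary alcohol should form under non-basic conditions without touching the lactone or either stereocenter.

**Step 6**
Reactants: 9 hydroxymethyl lactone
Product: 10 (4R,5S)-5-[3-methoxy-4-(triisopropylsilyloxy)phenyl]-4-[(triisopropylsilyloxy)methyl]dihydrofuran-2(3H)-one
Conditions: TIPSOTf, 2,6-lutidine, CH2Cl2, −78 to 0 °C
Reagents that add atoms: triisopropylsilyl trifluoromethanesulfonate, CC(C)[Si](OS(=O)(=O)C(F)(F)F)(C(C)C)C(C)C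
Why: Silyl triflate/lutidine silylation of the primary alcohol is fast and non-nucleophilic, which avoids base-induced translactonization and installs a bulky group that should not migrate to the neighbouring alkoxide in step 9.

**Step 7**
Reactants: 10 silyl-protected lactone
Product: 13 (4R,5S)-5-[3-methoxy-4-(triisopropylsilyloxy)phenyl]-3-methylene-4-[(triisopropylsilyloxy)methyl]dihydrofuran-2(3H)-one, via Mannich base 11 (not isolated), via trimethylammonium iodide 12 (not isolated)
Conditions: LiN(iPr)2, THF, −78 °C; Me2N=CH2+ I− (Eschenmoser's salt), −78 °C to rt; then MeI, MeOH, rt; then NaHCO3 (aq), CH2Cl2, rt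
Reagents that add atoms: N,N-dimethylmethyleneiminium iodide (Eschenmoser's salt), C=[N+](C)C.[I-]
Why: Standard lactone α-methylenation by Mannich reaction of the lithium enolate, exhaustive N-methylation and E1cB (Hofmann-type) elimination under bicarbonate; the transient α-center is erased.

**Step 8**
Reactants: 14 4-bromo-2,6-dimethoxyphenol
Product: 15 (4-bromo-2,6-dimethoxyphenoxy)(tert-butyl)dimethylsilane
Conditions: TBSCl, imidazole, DMF, rt
Reagents that add atoms: tert-butyldimethylsilyl chloride, CC(C)(C)[Si](C)(C)Cl
Why: Routine phenol silylation that masks the acidic OH so the bromide can undergo bromine–lithium exchange.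

**Step 9**
Reactants: 13 α-methylene lactone; 15 silyl-protected aryl bromide
Product: 18 {4-[tert-butyl(dimethyl)silyl]oxy-3,5-dimethoxyphenyl}{(3S,4R,5S)-5-[3-methoxy-4-(triisopropylsilyloxy)phenyl]-4-[(triisopropylsilyloxy)methyl]tetrahydrofuran-3-yl}methanone, via aryllithium 16 (not isolated), via hydroxy enone 17 (not isolated)
Conditions: 15, n-BuLi, THF, −78 °C; then 13, LaCl3·2LiCl, THF, −78 to 0 °C; NH4Cl (aq); then DBU, THF, rt
Reagents that add atoms: none
Why: Proposed new method: aryllithium 16 should add once to the lactone carbonyl of 13 (LaCl3·2LiCl activates the C=O and disfavours attack at the exocyclic CH2), the tetrahedral alkoxide should persist at −78 °C and on warming collapse with cleavage of the lactone acyl–oxygen bond to aryl vinyl ketone 17, whose benzylic alkoxide then adds to the methylene terminus, so that the lactone's alkyl oxygen is relayed from the former carbonyl carbon to the methylene carbon and becomes O1. The closest known reaction types are the single addition of aryllithiums to γ- and δ-lactones (as used for C-aryl glycosides) and base-mediated intramolecular oxa-Michael additions of γ-hydroxy vinyl ketones and vinyl sulfones; their combination as a lactone-to-tetrahydrofuran ring switch on an α-methylene-γ-butyrolactone is the untested part. The tetrahydrofuran closes in the 5-endo-trig mode (O1–C2 bond), which is geometrically strained for first-row nucleophiles but accessible for alkoxides on strongly polarized acceptors, and the only alternative closure, 5-exo attack at the ketone carbon, is reversible hemiketal formation. C5 and C4 are carried unchanged from 13 because no bond to them is broken, and the new C3 center α to the ketone is set under thermodynamic control by DBU-mediated enolization (directly or through reversible ring opening), which places the aroyl group trans to the C4 substituent and should give the all-trans ring. The step needs 1,2- over 1,4-addition, mono-addition and closure through the benzylic oxygen only; these are secured by the hard aryl nucleophile with Lewis-acid activation at low temperature, by the tetrahedral intermediate surviving until the aryllithium is consumed, and by the primary oxygen being blocked as a non-migrating triisopropylsilyl ether.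

**Step 10**
Reactants: 18 tris-silyl ether
Product: 19 (4-hydroxy-3,5-dimethoxyphenyl)[(3S,4R,5S)-5-(4-hydroxy-3-methoxyphenyl)-4-(hydroxymethyl)tetrahydrofuran-3-yl]methanone
Conditions: Bu4NF, AcOH, THF, 0 °C to rt
Reagents that add atoms: none
Why: Fluoride-mediated cleavage of the two aryl silyl ethers and the primary silyl ether, buffered with acetic acid to keep the β-alkoxy ketone from ring opening, should free both phenols and the alcohol with C3 already in its thermodynamic configuration.

**Compound list**
1 | vanillin (4-hydroxy-3-methoxybenzaldehyde) | COc1cc(C=O)ccc1O | starting material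
2 | 3-methoxy-4-(triisopropylsilyloxy)benzaldehyde | COc1cc(C=O)ccc1O[Si](C(C)C)(C(C)C)C(C)C | intermediate
3 | (S)-4-benzyloxazolidin-2-one | O=C1N[C@@H](Cc2ccccc2)CO1 | starting material
4 | methyl 4-chloro-4-oxobutanoate | COC(=O)CCC(=O)Cl | starting material
5 | methyl 4-[(S)-4-benzyl-2-oxooxazolidin-3-yl]-4-oxobutanoate | COC(=O)CCC(=O)N1[C@@H](Cc2ccccc2)COC1=O | intermediate
6 | methyl (3S,4S)-3-[(S)-4-benzyl-2-oxooxazolidine-3-carbonyl]-4-hydroxy-4-[3-methoxy-4-(triisopropylsilyloxy)phenyl]butanoate (syn-aldol adduct, not isolated) | COC(=O)C[C@@H]([C@H](O)c1ccc(O[Si](C(C)C)(C(C)C)C(C)C)c(OC)c1)C(=O)N1[C@@H](Cc2ccccc2)COC1=O | intermediate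
7 | (S)-4-benzyl-3-{(2S,3S)-2-[3-methoxy-4-(triisopropylsilyloxy)phenyl]-5-oxotetrahydrofuran-3-carbonyl}oxazolidin-2-one (trans lactone) | O=C1C[C@H](C(=O)N2[C@@H](Cc3ccccc3)COC2=O)[C@@H](c2ccc(O[Si](C(C)C)(C(C)C)C(C)C)c(OC)c2)O1 | intermediate
8 | (2S,3S)-2-[3-methoxy-4-(triisopropylsilyloxy)phenyl]-5-oxotetrahydrofuran-3-carboxylic acid | O=C1C[C@H](C(=O)O)[C@@H](c2ccc(O[Si](C(C)C)(C(C)C)C(C)C)c(OC)c2)O1 | intermediate
9 | (4R,5S)-4-(hydroxymethyl)-5-[3-methoxy-4-(triisopropylsilyloxy)phenyl]dihydrofuran-2(3H)-one | O=C1C[C@H](CO)[C@@H](c2ccc(O[Si](C(C)C)(C(C)C)C(C)C)c(OC)c2)O1 | intermediate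
10 | (4R,5S)-5-[3-methoxy-4-(triisopropylsilyloxy)phenyl]-4-[(triisopropylsilyloxy)methyl]dihydrofuran-2(3H)-one | O=C1C[C@H](CO[Si](C(C)C)(C(C)C)C(C)C)[C@@H](c2ccc(O[Si](C(C)C)(C(C)C)C(C)C)c(OC)c2)O1 | intermediate
11 | (3R,4R,5S)-3-[(dimethylamino)methyl]-5-[3-methoxy-4-(triisopropylsilyloxy)phenyl]-4-[(triisopropylsilyloxy)methyl]dihydrofuran-2(3H)-one (Mannich base, 3,4-trans, not isolated) | O=C1[C@@H](CN(C)C)[C@H](CO[Si](C(C)C)(C(C)C)C(C)C)[C@@H](c2ccc(O[Si](C(C)C)(C(C)C)C(C)C)c(OC)c2)O1 | intermediate
12 | trimethylammonium iodide (methiodide) of 11 (not isolated) | O=C1[C@@H](C[N+](C)(C)C)[C@H](CO[Si](C(C)C)(C(C)C)C(C)C)[C@@H](c2ccc(O[Si](C(C)C)(C(C)C)C(C)C)c(OC)c2)O1.[I-] | intermediate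
13 | (4R,5S)-5-[3-methoxy-4-(triisopropylsilyloxy)phenyl]-3-methylene-4-[(triisopropylsilyloxy)methyl]dihydrofuran-2(3H)-one | O=C1C(=C)[C@H](CO[Si](C(C)C)(C(C)C)C(C)C)[C@@H](c2ccc(O[Si](C(C)C)(C(C)C)C(C)C)c(OC)c2)O1 | intermediate
14 | 4-bromo-2,6-dimethoxyphenol | COc1cc(Br)cc(OC)c1O | starting material
15 | (4-bromo-2,6-dimethoxyphenoxy)(tert-butyl)dimethylsilane | COc1cc(Br)cc(OC)c1O[Si](C)(C)C(C)(C)C | intermediate
16 | [4-(tert-butyldimethylsilyloxy)-3,5-dimethoxyphenyl]lithium (not isolated) | [Li]c1cc(OC)c(O[Si](C)(C)C(C)(C)C)c(OC)c1 | intermediate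
17 | (3R,4S)-1-[4-(tert-butyldimethylsilyloxy)-3,5-dimethoxyphenyl]-4-hydroxy-4-[3-methoxy-4-(triisopropylsilyloxy)phenyl]-2-methylene-3-[(triisopropylsilyloxy)methyl]butan-1-one (formed as its alkoxide, not isolated) | C=C(C(=O)c1cc(OC)c(O[Si](C)(C)C(C)(C)C)c(OC)c1)[C@H](CO[Si](C(C)C)(C(C)C)C(C)C)[C@H](O)c1ccc(O[Si](C(C)C)(C(C)C)C(C)C)c(OC)c1 | intermediate
18 | {4-[tert-butyl(dimethyl)silyl]oxy-3,5-dimethoxyphenyl}{(3S,4R,5S)-5-[3-methoxy-4-(triisopropylsilyloxy)phenyl]-4-[(triisopropylsilyloxy)methyl]tetrahydrofuran-3-yl}methanone (all-trans) | COc1cc([C@H]2OC[C@@H](C(=O)c3cc(OC)c(O[Si](C)(C)C(C)(C)C)c(OC)c3)[C@@H]2CO[Si](C(C)C)(C(C)C)C(C)C)ccc1O[Si](C(C)C)(C(C)C)C(C)C | intermediate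
19 | (4-hydroxy-3,5-dimethoxyphenyl)[(3S,4R,5S)-5-(4-hydroxy-3-methoxyphenyl)-4-(hydroxymethyl)tetrahydrofuran-3-yl]methanone | COc1cc([C@H]2OC[C@@H](C(=O)c3cc(OC)c(O)c(OC)c3)[C@@H]2CO)ccc1O | target

**Step count and risks**
Total steps: 10. Longest linear sequence: 8 steps (steps 2, 3, 4, 5, 6, 7, 9, 10; the branch through step 1 is equally long).

Steps most likely to fail:

Step 9. The aryl nucleophile may add in conjugate fashion to the exocyclic methylene or start anionic oligomerization instead of attacking the carbonyl, or a second addition may occur once the ketone is unmasked. The fallback removes the Michael acceptor from the addition step and uses only known reaction types. It sets out from compound 11, isolated by stopping step 7 after the Mannich stage. Aryllithium 16 is added at −78 °C to the saturated lactone 11 (single addition of an aryllithium to a γ-lactone) to give, after NH4Cl work-up, the γ-hydroxy Mannich-base ketone F1. N-Methylation with MeI in MeOH gives the methiodide F2, and NaHCO3 induces the classical E1cB loss of trimethylamine to the aryl vinyl ketone 17. DBU in THF then closes 17 by oxa-Michael addition and equilibrates C3, and the route is rejoined at compound 18.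

Step 4. Hydroxide may open the lactone before the imide is cleaved, exposing a β-alkoxide that fragments by retro-aldol, and the aryl silyl ether may be partly lost in the basic peroxide medium. The fallback replaces hydrolysis by reductive removal of the auxiliary. It sets out from compound 7, which is treated with LiBH4 and one equivalent of MeOH in THF at 0 °C; the activated imide should be reduced faster than the lactone. This gives the alcohol directly and rejoins the route at compound 9, bypassing compound 8 and step 5; no compound outside the list is made (F0).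

Step 10. Basic fluoride may trigger retro-oxa-Michael opening of the β-alkoxy ketone once the phenols are free, and the hindered primary silyl ether may be removed incompletely under buffered conditions. The fallback splits the deprotection into two mechanistically different stages. It sets out from compound 18. KHF2 in MeOH at rt, which is selective for aryl silyl ethers, should give the bis-phenol primary silyl ether F3. The remaining alkyl silyl ether is then cleaved under acidic, non-basic conditions (HF·pyridine, THF/pyridine, rt), rejoining the route at compound 19.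

**Further compounds**
F1 | step 9 | (2R,3R,4S)-1-[4-(tert-butyldimethylsilyloxy)-3,5-dimethoxyphenyl]-2-[(dimethylamino)methyl]-4-hydroxy-4-[3-methoxy-4-(triisopropylsilyloxy)phenyl]-3-[(triisopropylsilyloxy)methyl]butan-1-one | O=C(c1cc(OC)c(O[Si](C)(C)C(C)(C)C)c(OC)c1)[C@@H](CN(C)C)[C@H](CO[Si](C(C)C)(C(C)C)C(C)C)[C@H](O)c1ccc(O[Si](C(C)C)(C(C)C)C(C)C)c(OC)c1
F2 | step 9 | trimethylammonium iodide (methiodide) of F1 | O=C(c1cc(OC)c(O[Si](C)(C)C(C)(C)C)c(OC)c1)[C@@H](C[N+](C)(C)C)[C@H](CO[Si](C(C)C)(C(C)C)C(C)C)[C@H](O)c1ccc(O[Si](C(C)C)(C(C)C)C(C)C)c(OC)c1.[I-]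
F0 | step 4 | none | none
F3 | step 10 | (4-hydroxy-3,5-dimethoxyphenyl){(3S,4R,5S)-5-(4-hydroxy-3-methoxyphenyl)-4-[(triisopropylsilyloxy)methyl]tetrahydrofuran-3-yl}methanone | COc1cc([C@H]2OC[C@@H](C(=O)c3cc(OC)c(O)c(OC)c3)[C@@H]2CO[Si](C(C)C)(C(C)C)C(C)C)ccc1O
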